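**Plan**

Numbering: ring C1 (C=O), C2=C3, C4 (OMe), C5 (CH2), C6 (quaternary); Cα is the CH(CH3) carbon attached to C6.
Enabling feature: C6 bears two CH2 groups. Ring C5 leads to oxygenated C4, and the allyl CH2 leads to an sp2 CH. Both end carbons are masked aldehyde carbons, so with two CH2CHO arms C6 is no longer a stereocentre, and C3 (the enone β-carbon) can attack C4 as an alkenyl-metal nucleophile.
Retrosynthetic cuts in order: allyl C=C (methylenation); O–CH3; ring bond C3–C4 (back to a (Z)-β-iodoenone dialdehyde); the two CHO carbons rejoined as a cyclopentene C=C; C3–I; C1–C2 (ethynyl addition); aryl–C(=O) (aryllithium on a lactone); the two C6–CH2 bonds (bis-alkylation of a succinic half-ester).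
Forward order of rings: cyclopentene (annulation), then a spiro-γ-lactone (formed, then opened by the aryl group), then cleavage of the cyclopentene, and last the cyclohexenone.
Stereochemistry: Cα comes from the chiral pool and is kept away from enolising conditions. C4 and C6 are created together in the ring closure, C4 by a chiral ligand on chromium and C6 by the half-chair that ties it to C4.

Key step: step 9

Assumption 1: the 4-methyl half-ester of (S)-methylsuccinic acid (compound 1) is taken as a catalogue compound.
Assumption 2: the (S)-valinol-derived oxazoline–sulfonamide ligand, taken as an available reagent, is assumed to direct the alkenyl group to the Si face of the aldehyde and to be matched with (S)-Cα. Its mirror image is made in the same way from (R)-valinol.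

**Route**

Step 1
Reactants: 1 (S)-4-methoxy-2-methyl-4-oxobutanoic acid; 2 cis-1,4-dichlorobut-2-ene
Product: 4 (S)-2-[1-(methoxycarbonyl)cyclopent-3-en-1-yl]propanoic acid, via monoalkylated allylic chloride 3 (not isolated)
Conditions: LiN(i-Pr)2 (2.2 equiv), THF, −78 °C; 2 (1.2 equiv), DMPU, −78 to −20 °C; LiN(i-Pr)2 (1.3 equiv), −78 °C to rt; 1 M HCl
Reagents that add atoms: cis-1,4-dichlorobut-2-ene (2), ClC/C=C\CCl
Why: Double enolate alkylation (cyclopentannulation) of a half-ester dianion, in which the carboxylate keeps Cα–H from being removed so that only the ester CH2 is enolised, the first SN2 displacement gives 3, and the cis alkene allows the second, intramolecular 5-exo-tet displacement; Cα is untouched and the new quaternary carbon carries two identical ring arms, so no new stereocentre arises.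

Step 2
Reactants: 4 (S)-2-[1-(methoxycarbonyl)cyclopent-3-en-1-yl]propanoic acid
Product: 6 (S)-4-methyl-2-oxaspiro[4.4]non-7-en-3-one, via hydroxy acid 5 (not isolated)
Conditions: LiBEt3H (3.3 equiv), THF, 0 °C to rt; then 2 M HCl, rt
Reagents that add atoms: none
Why: Chemoselective hydride reduction of an ester beside a lithium carboxylate, which LiBEt3H neither reduces nor turns into a hydroborating borane, followed by acid-catalysed γ-lactonisation helped by the gem-dialkyl effect; Cα sits next to a carboxylate and is not enolised.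

Step 3
Reactants: 6 (S)-4-methyl-2-oxaspiro[4.4]non-7-en-3-one; 7 4-bromo-1,2-dimethoxybenzene
Product: 9 (S)-1-(3,4-dimethoxyphenyl)-2-[1-(hydroxymethyl)cyclopent-3-en-1-yl]propan-1-one, via 3,4-dimethoxyphenyllithium 8 (not isolated)
Conditions: 7, n-BuLi (1.0 equiv to 7), THF, −78 °C; then 6, −78 °C; AcOH in THF, −78 °C
Reagents that add atoms: 4-bromo-1,2-dimethoxybenzene (7), COc1ccc(Br)cc1OC
Why: Bromine–lithium exchange and single addition of an aryllithium to a γ-lactone, where the lithium hemiketal persists at −78 °C and collapses only on the cold acidic quench, so neither a second addition nor enolisation of the new ketone at Cα should occur.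

Step 4
Reactants: 9 (S)-1-(3,4-dimethoxyphenyl)-2-[1-(hydroxymethyl)cyclopent-3-en-1-yl]propan-1-one
Product: 10 1-[(S)-1-(3,4-dimethoxyphenyl)-1-oxopropan-2-yl]cyclopent-3-ene-1-carbaldehyde
Conditions: n-Pr4N[RuO4] (5 mol%), 4-methylmorpholine N-oxide, 4 Å molecular sieves, CH2Cl2, rt
Reagents that add atoms: none
Why: Ley–Griffith oxidation of a neopentyl primary alcohol under neutral conditions, which draws the open hydroxy ketone out of any hemiketal and gives an aldehyde without α-hydrogen, while Cα meets neither acid nor strong base.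

Step 5
Reactants: 10 1-[(S)-1-(3,4-dimethoxyphenyl)-1-oxopropan-2-yl]cyclopent-3-ene-1-carbaldehyde; 11 ethynylmagnesium bromide
Product: 12 (2S)-1-(3,4-dimethoxyphenyl)-2-[1-(1-hydroxyprop-2-yn-1-yl)cyclopent-3-en-1-yl]propan-1-one (both carbinol epimers)
Conditions: 11 (1.2 equiv), THF, −78 to −20 °C; aq. NH4Cl
Reagents that add atoms: ethynylmagnesium bromide (11), C#C[Mg]Br
Why: Grignard 1,2-addition in which the small, weakly basic acetylide prefers the aldehyde to the hindered, donor-deactivated aryl ketone; the new carbinol centre forms without control and is erased in step 6.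

Step 6
Reactants: 12 (2S)-1-(3,4-dimethoxyphenyl)-2-[1-(1-hydroxyprop-2-yn-1-yl)cyclopent-3-en-1-yl]propan-1-one
Product: 13 (S)-1-(3,4-dimethoxyphenyl)-2-[1-(prop-2-ynoyl)cyclopent-3-en-1-yl]propan-1-one
Conditions: Dess–Martin periodinane, NaHCO3, CH2Cl2, 0 °C to rt
Reagents that add atoms: none
Why: Dess–Martin oxidation of a propargylic alcohol under buffered, non-nucleophilic conditions that spare the terminal ynone and Cα and suppress acid-induced dehydration of any hemiketal.

Step 7
Reactants: 13 (S)-1-(3,4-dimethoxyphenyl)-2-[1-(prop-2-ynoyl)cyclopent-3-en-1-yl]propan-1-one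
Product: 14 (S)-1-(3,4-dimethoxyphenyl)-2-{1-[(Z)-3-iodoprop-2-enoyl]cyclopent-3-en-1-yl}propan-1-one
Conditions: NaI (1.2 equiv), AcOH, rt, dark
Reagents that add atoms: sodium iodide, [Na+].[I-]
Why: Hydroiodination of an ynone by conjugate addition of iodide and kinetic protonation of the allenol (net anti addition), the standard entry to (Z)-β-iodoenones; the isolated ring alkene is not protonated by AcOH.

Step 8
Reactants: 14 (S)-1-(3,4-dimethoxyphenyl)-2-{1-[(Z)-3-iodoprop-2-enoyl]cyclopent-3-en-1-yl}propan-1-one
Product: 16 3-[(S)-1-(3,4-dimethoxyphenyl)-1-oxopropan-2-yl]-3-[(Z)-3-iodoprop-2-enoyl]pentanedial, via secondary ozonide 15 (not isolated)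
Conditions: O3, CH2Cl2, −78 °C, Sudan Red 7B as end-point indicator; Me2S, −78 °C to rt; dried azeotropically and used at once
Reagents that add atoms: ozone, [O-][O+]=O
Why: Ozonolysis with reductive work-up, in which the electrophilic dipole attacks the strained, electron-rich cis-disubstituted alkene well before the acceptor- and iodine-substituted alkene or the acylated arene; the central carbon of 16 bears two identical arms and is still not stereogenic.

Step 9
Reactants: 16 3-[(S)-1-(3,4-dimethoxyphenyl)-1-oxopropan-2-yl]-3-[(Z)-3-iodoprop-2-enoyl]pentanedial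
Product: 18 2-{(1S,5R)-1-[(S)-1-(3,4-dimethoxyphenyl)-1-oxopropan-2-yl]-5-hydroxy-2-oxocyclohex-3-en-1-yl}acetaldehyde, via alkenylchromium species 17 (not isolated)
Conditions: CrCl2 (4 equiv), N-{2-[(S)-4-isopropyl-4,5-dihydrooxazol-2-yl]-6-methylphenyl}methanesulfonamide (4.4 equiv), Et3N (4 equiv), THF, rt, 1 h; NiCl2 (0.1 equiv); 16 added by syringe pump to ca. 2 mM, rt; aqueous work-up
Reagents that add atoms: none
Why: Proposed new method: zerovalent nickel, formed from NiCl2 by divalent chromium, inserts into the C3–I bond with retention, and transmetalation passes the (Z)-alkenyl group to ligand-bound trivalent chromium (17), which is nucleophilic enough for an aldehyde but not for a ketone. The closest known reaction types are intramolecular Nozaki–Hiyama–Kishi cyclisations of iodoalkenyl aldehydes, ligand-controlled asymmetric Nozaki–Hiyama–Kishi alkenylations and couplings of (Z)-β-iodoacrylates with aldehydes, whereas a β-chromio enone choosing between two diastereotopic CH2CHO groups has no precedent. The cyclohexenone closes in the 6-exo-trig mode at the aldehyde carbon (C3–C4 bond, C=O exocyclic), and only the cis iodoalkene brings C3 within reach of C4. C4 is set by the oxazoline–sulfonamide ligand, which leaves the Si face of the bound aldehyde open and so gives the (R)-carbinol. C6 is fixed in the same event: in the half-chair transition state the chromium-bound oxygen on C4 and the branched Cα substituent on C6 both sit equatorial (1,3-cis) while the slimmer unreacted CH2CHO arm goes axial, and only the pro-R arm can present its Si face in that arrangement, with the resident (S)-Cα centre adding a bias that the ligand enantiomer has to match. The step needs arm (group) selectivity, aldehyde-over-ketone chemoselectivity and ring closure over oligomerisation, secured in turn by the size difference between the Cα branch and the CH2CHO arm together with the ligand, by the hindered and donor-deactivated aryl ketone, and by the single C–I bond per molecule combined with slow addition at high dilution.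

Step 10
Reactants: 18 2-{(1S,5R)-1-[(S)-1-(3,4-dimethoxyphenyl)-1-oxopropan-2-yl]-5-hydroxy-2-oxocyclohex-3-en-1-yl}acetaldehyde
Product: 19 2-{(1S,5R)-1-[(S)-1-(3,4-dimethoxyphenyl)-1-oxopropan-2-yl]-5-methoxy-2-oxocyclohex-3-en-1-yl}acetaldehyde
Conditions: MeOTf (3 equiv), 2,6-di-tert-butyl-4-methylpyridine (4 equiv), CH2Cl2, 0 °C to rt
Reagents that add atoms: methyl trifluoromethanesulfonate, COS(=O)(=O)C(F)(F)F
Why: O-alkylation of a secondary allylic alcohol with a hard methylating agent and a non-nucleophilic hindered pyridine, chosen because alkoxide conditions would endanger the γ-oxygenated enone, the aldehyde and Cα; the C4–O bond is not broken, so the configuration is retained.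

Step 11
Reactants: 19 2-{(1S,5R)-1-[(S)-1-(3,4-dimethoxyphenyl)-1-oxopropan-2-yl]-5-methoxy-2-oxocyclohex-3-en-1-yl}acetaldehyde
Product: 20 (4R,6R)-6-[(S)-1-(3,4-dimethoxyphenyl)-1-oxopropan-2-yl]-4-methoxy-6-(prop-2-en-1-yl)cyclohex-2-en-1-one
Conditions: Ph3PCH3Br (1.1 equiv), KN(SiMe3)2 (1.05 equiv), THF, 0 °C; then 19, −78 °C
Reagents that add atoms: methyltriphenylphosphonium bromide, C[P+](c1ccccc1)(c1ccccc1)c1ccccc1.[Br-]
Why: Wittig methylenation, in which one equivalent of the unstabilised ylide at −78 °C reacts with the unhindered aldehyde much faster than with either ketone (both flanked by C6 or Cα), and the short, cold contact with base protects Cα and C4; the C6 descriptor changes from S to R only because the CIP ranking of the arm changes.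

**Compound list**

1 | (S)-4-methoxy-2-methyl-4-oxobutanoic acid | COC(=O)C[C@H](C)C(=O)O | starting material
2 | cis-1,4-dichlorobut-2-ene | ClC/C=C\CCl | starting material
3 | (2S,5Z)-7-chloro-3-(methoxycarbonyl)-2-methylhept-5-enoic acid (lithium salt in the flask; C3 epimers) | COC(=O)C(C/C=C\CCl)[C@H](C)C(=O)O | intermediate
4 | (S)-2-[1-(methoxycarbonyl)cyclopent-3-en-1-yl]propanoic acid | COC(=O)C1(CC=CC1)[C@H](C)C(=O)O | intermediate
5 | (S)-2-[1-(hydroxymethyl)cyclopent-3-en-1-yl]propanoic acid | OCC1(CC=CC1)[C@H](C)C(=O)O | intermediate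
6 | (S)-4-methyl-2-oxaspiro[4.4]non-7-en-3-one | C[C@@H]1C(=O)OCC12CC=CC2 | intermediate
7 | 4-bromo-1,2-dimethoxybenzene | COc1ccc(Br)cc1OC | starting material
8 | 3,4-dimethoxyphenyllithium | [Li]c1ccc(OC)c(OC)c1 | intermediate
9 | (S)-1-(3,4-dimethoxyphenyl)-2-[1-(hydroxymethyl)cyclopent-3-en-1-yl]propan-1-one | OCC1(CC=CC1)[C@H](C)C(=O)c1ccc(OC)c(OC)c1 | intermediate
10 | 1-[(S)-1-(3,4-dimethoxyphenyl)-1-oxopropan-2-yl]cyclopent-3-ene-1-carbaldehyde | O=CC1(CC=CC1)[C@H](C)C(=O)c1ccc(OC)c(OC)c1 | intermediate
11 | ethynylmagnesium bromide | C#C[Mg]Br | starting material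
12 | (2S)-1-(3,4-dimethoxyphenyl)-2-[1-(1-hydroxyprop-2-yn-1-yl)cyclopent-3-en-1-yl]propan-1-one (both carbinol epimers) | C#CC(O)C1(CC=CC1)[C@H](C)C(=O)c1ccc(OC)c(OC)c1 | intermediate
13 | (S)-1-(3,4-dimethoxyphenyl)-2-[1-(prop-2-ynoyl)cyclopent-3-en-1-yl]propan-1-one | C#CC(=O)C1(CC=CC1)[C@H](C)C(=O)c1ccc(OC)c(OC)c1 | intermediate
14 | (S)-1-(3,4-dimethoxyphenyl)-2-{1-[(Z)-3-iodoprop-2-enoyl]cyclopent-3-en-1-yl}propan-1-one | I/C=C\C(=O)C1(CC=CC1)[C@H](C)C(=O)c1ccc(OC)c(OC)c1 | intermediate
15 | (S)-1-(3,4-dimethoxyphenyl)-2-{3-[(Z)-3-iodoprop-2-enoyl]-6,7,8-trioxabicyclo[3.2.1]octan-3-yl}propan-1-one (secondary ozonide) | I/C=C\C(=O)C1(CC2OOC(C1)O2)[C@H](C)C(=O)c1ccc(OC)c(OC)c1 | intermediate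
16 | 3-[(S)-1-(3,4-dimethoxyphenyl)-1-oxopropan-2-yl]-3-[(Z)-3-iodoprop-2-enoyl]pentanedial | O=CCC(CC=O)([C@H](C)C(=O)c1ccc(OC)c(OC)c1)C(=O)/C=C\I | intermediate
17 | (Z)-alkenylchromium chloride derived from 16, C3–Cr in place of C3–I, sulfonamide ligand N-bound (solvent ligands omitted) | O=CCC(CC=O)([C@H](C)C(=O)c1ccc(OC)c(OC)c1)C(=O)/C=C\[Cr](Cl)N(S(C)(=O)=O)c1c(C)cccc1C1=N[C@@H](C(C)C)CO1 | intermediate
18 | 2-{(1S,5R)-1-[(S)-1-(3,4-dimethoxyphenyl)-1-oxopropan-2-yl]-5-hydroxy-2-oxocyclohex-3-en-1-yl}acetaldehyde | O=CC[C@]1([C@H](C)C(=O)c2ccc(OC)c(OC)c2)C[C@@H](O)C=CC1=O | intermediate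
19 | 2-{(1S,5R)-1-[(S)-1-(3,4-dimethoxyphenyl)-1-oxopropan-2-yl]-5-methoxy-2-oxocyclohex-3-en-1-yl}acetaldehyde | O=CC[C@]1([C@H](C)C(=O)c2ccc(OC)c(OC)c2)C[C@@H](OC)C=CC1=O | intermediate
20 | (4R,6R)-6-[(S)-1-(3,4-dimethoxyphenyl)-1-oxopropan-2-yl]-4-methoxy-6-(prop-2-en-1-yl)cyclohex-2-en-1-one | C=CC[C@]1([C@H](C)C(=O)c2ccc(OC)c(OC)c2)C[C@@H](OC)C=CC1=O | target

Total step count: 11. Longest linear sequence: 11 steps (1 to 20).

**Steps most likely to fail**

Step 9 (new method).
- Risk: discrimination between the two arms may be weak if ligand control and the conformational bias of the half-chair do not reinforce each other. The alkenylchromium may be protonated before it reaches an aldehyde. Intermolecular coupling may compete with ring closure.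
- Fallback: this uses known chemistry. The C3–C4 bond is made intermolecularly and the ring is closed at C2=C3 by olefin metathesis. It sets out from 10 and returns at 18. Vinylmagnesium bromide adds to 10 to give the allylic alcohol F1, and Dess–Martin oxidation gives the vinyl ketone F2. Ozonolysis of the cyclopentene, which is far more electron-rich than the acryloyl group, gives the acryloyl dialdehyde F3. One aldehyde is then vinylated with a deficit of iodoethene under the ligand-controlled CrCl2/NiCl2 conditions established for intermolecular alkenylation. The resulting alkoxide masks the second aldehyde as a lactolate, and the product is the (5R)-hydroxy aldehyde F4 as both epimers at the quaternary carbon. Ring-closing metathesis with the second-generation Hoveyda–Grubbs catalyst (H2IMes)Cl2Ru=CH(2-i-PrOC6H4) gives 18 together with the quaternary-carbon epimer F5. F5 is removed by chromatography, because only it has OH and CH2CHO on the same ring face and can fold into a bridged lactol. This path gives up group selection at C6.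

Step 1.
- Risk: the second displacement may follow the SN2' course and close a three-membered ring instead of the cyclopentene. One dichloride may bridge two dianions. The second enolisation next to the branched Cα may stay incomplete.
- Fallback: two intermolecular allylations and a metathesis replace the bis-electrophile. It sets out from 1 and returns at 4. The dianion of 1 (LiN(i-Pr)2, 2.2 equiv) is allylated with allyl bromide to the monoallyl half-ester F6. A second enolisation and allylation give the diallyl half-ester F7. Ring-closing metathesis with the second-generation Grubbs catalyst (H2IMes)(PCy3)Cl2Ru=CHPh then closes the cyclopentene of 4.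

Step 8.
- Risk: ozone may not stop at the cyclopentene and may begin to degrade the dimethoxyarene or the iodoalkene. The sulfide used to reduce the ozonide may isomerise or displace the vinylic iodide on warming.
- Fallback: cleavage through a glycol replaces the dipolar cycloaddition and its reductive work-up. It sets out from 14 and returns at 16. Catalytic OsO4, with NaIO4 as the only oxidant and 2,6-lutidine as a non-nucleophilic buffer in dioxane–water, dihydroxylates the electron-rich ring alkene to the cis-diol F8. Periodate cleaves F8 to 16, so neither a reductant nor a nucleophilic amine meets the iodoenone.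

**Further compounds**

F1 | step 9 | (2S)-1-(3,4-dimethoxyphenyl)-2-[1-(1-hydroxyprop-2-en-1-yl)cyclopent-3-en-1-yl]propan-1-one (both carbinol epimers) | C=CC(O)C1(CC=CC1)[C@H](C)C(=O)c1ccc(OC)c(OC)c1
F2 | step 9 | (S)-1-(3,4-dimethoxyphenyl)-2-[1-(prop-2-enoyl)cyclopent-3-en-1-yl]propan-1-one | C=CC(=O)C1(CC=CC1)[C@H](C)C(=O)c1ccc(OC)c(OC)c1
F3 | step 9 | 3-[(S)-1-(3,4-dimethoxyphenyl)-1-oxopropan-2-yl]-3-(prop-2-enoyl)pentanedial | O=CCC(CC=O)([C@H](C)C(=O)c1ccc(OC)c(OC)c1)C(=O)C=C
F4 | step 9 | (5R)-3-[(S)-1-(3,4-dimethoxyphenyl)-1-oxopropan-2-yl]-5-hydroxy-3-(prop-2-enoyl)hept-6-enal (both C3 epimers) | O=CCC(C[C@@H](O)C=C)([C@H](C)C(=O)c1ccc(OC)c(OC)c1)C(=O)C=C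
F5 | step 9 | 2-{(1R,5R)-1-[(S)-1-(3,4-dimethoxyphenyl)-1-oxopropan-2-yl]-5-hydroxy-2-oxocyclohex-3-en-1-yl}acetaldehyde | O=CC[C@@]1([C@H](C)C(=O)c2ccc(OC)c(OC)c2)C[C@@H](O)C=CC1=O
F6 | step 1 | (2S)-3-(methoxycarbonyl)-2-methylhex-5-enoic acid (C3 epimers) | COC(=O)C(CC=C)[C@H](C)C(=O)O
F7 | step 1 | (2S)-3-(methoxycarbonyl)-2-methyl-3-(prop-2-en-1-yl)hex-5-enoic acid | COC(=O)C(CC=C)(CC=C)[C@H](C)C(=O)O
F8 | step 8 | (S)-2-{cis-3,4-dihydroxy-1-[(Z)-3-iodoprop-2-enoyl]cyclopentyl}-1-(3,4-dimethoxyphenyl)propan-1-one | I/C=C\C(=O)C1(C[C@H](O)[C@H](O)C1)[C@H](C)C(=O)c1ccc(OC)c(OC)c1
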